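**Strategy.** The pyran ring (ring C) is closed at C2–C3. C2 sits between the ether oxygen O1 and C3, the stereogenic carbon that carries ring B, so at the alkene oxidation level C2=C3 is an aryl enol ether. Ring-closing metathesis of an aryl vinyl ether on ring A with a 2-arylallyl side chain (C4, C3, ring B) forms this bond and the whole 3-aryl-4H-chromene skeleton in one operation. The diene comes from a ring B vinyl Grignard reagent and a ring A ortho-quinone methide. Iridium-catalysed hydrogenation then sets C3, and the 2-methylbut-3-en-2-yl group is installed late by Claisen rearrangement of a 4'-O-prenyl ether.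

Key step: step 9

Remark: isoflavan numbering is used (O1, C2, C3, C4, C4a to C8a for rings C and A; primed locants for ring B); the stereocentre C3 of the target is (S); 1, 6 and all reagents named are taken to be catalogue chemicals.

Step 1
Reactants: 1 1-(2,3,4-trihydroxyphenyl)ethanone
Product: 2 1-[4-(benzyloxy)-2,3-dihydroxyphenyl]ethanone
Conditions: BnBr (1.05 equiv), NaHCO3 (1.5 equiv), KI (0.1 equiv), DMF, 40 °C
Reagents that add atoms: benzyl bromide BrCc1ccccc1
Why: Williamson etherification; the 4-OH, para to the acetyl group and not chelated, should be the most acidic and most accessible hydroxyl under weak base, whereas 2-OH is hydrogen-bonded to the carbonyl and 3-OH is flanked on both sides.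

Step 2
Reactants: 2 1-[4-(benzyloxy)-2,3-dihydroxyphenyl]ethanone
Product: 3 1-[4-(benzyloxy)-2-hydroxy-3-(methoxymethoxy)phenyl]ethanone
Conditions: MOMCl (1.1 equiv), i-Pr2NEt (1.5 equiv), CH2Cl2, 0 °C to rt
Reagents that add atoms: chloromethyl methyl ether COCCl
Why: O-alkylation with an amine base should take only the free 3-OH, because the 2-OH chelated to the ketone is not engaged without full deprotonation.

Step 3
Reactants: 3 1-[4-(benzyloxy)-2-hydroxy-3-(methoxymethoxy)phenyl]ethanone
Product: 4 1-[4-(benzyloxy)-2-methoxy-3-(methoxymethoxy)phenyl]ethanone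
Conditions: MeI (3 equiv), K2CO3 (2 equiv), DMF, 45 °C
Reagents that add atoms: iodomethane CI
Why: Williamson methylation of the last, chelated phenol under forcing carbonate conditions fixes the 2'-methoxy group; the base is too weak to enolise the ketone.

Step 4
Reactants: 4 1-[4-(benzyloxy)-2-methoxy-3-(methoxymethoxy)phenyl]ethanone
Product: 5 (E)-N'-{1-[4-(benzyloxy)-2-methoxy-3-(methoxymethoxy)phenyl]ethylidene}-2,4,6-triisopropylbenzenesulfonohydrazide
Conditions: 2,4,6-triisopropylbenzenesulfonyl hydrazide (1.1 equiv), PPTS (5 mol %), 4 Å MS, THF, rt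
Reagents that add atoms: 2,4,6-triisopropylbenzenesulfonyl hydrazide CC(C)c1cc(C(C)C)c(S(=O)(=O)NN)c(C(C)C)c1
Why: Hydrazone condensation under mild acid catalysis that the MOM acetal tolerates; the triisopropylphenyl group prevents ortho-lithiation of the sulfonyl ring in the next step.

Step 5
Reactants: 6 2,4-dihydroxybenzaldehyde
Product: 7 2,4-bis(tert-butoxycarbonyloxy)benzaldehyde
Conditions: Boc2O (2.3 equiv), DMAP (5 mol %), i-Pr2NEt (2.5 equiv), THF, 0 °C to rt
Reagents that add atoms: di-tert-butyl dicarbonate CC(C)(C)OC(=O)OC(=O)OC(C)(C)C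
Why: DMAP-catalysed O-acylation converts both phenols into tert-butyl carbonates; the ortho carbonate is the later trigger for quinone methide formation and the para carbonate protects O7.

Step 6
Reactants: 7 2,4-bis(tert-butoxycarbonyloxy)benzaldehyde
Product: 8 2,4-bis(tert-butoxycarbonyloxy)benzyl alcohol
Conditions: NaBH4 (0.6 equiv), THF–H2O (9:1), 0 °C, 20 min; pH 7 buffer
Reagents that add atoms: none
Why: Borohydride reduction of the aldehyde at 0 °C with a neutral quench should spare the hindered carbonates and avoid premature carbonate migration.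

Step 7
Reactants: 5 (E)-N'-{1-[4-(benzyloxy)-2-methoxy-3-(methoxymethoxy)phenyl]ethylidene}-2,4,6-triisopropylbenzenesulfonohydrazide; 8 2,4-bis(tert-butoxycarbonyloxy)benzyl alcohol
Product: 12 tert-butyl 4-{2-[4-(benzyloxy)-2-methoxy-3-(methoxymethoxy)phenyl]prop-2-en-1-yl}-3-hydroxyphenyl carbonate, via vinyllithium 9 (not isolated), via vinylmagnesium bromide 10 (not isolated), via ortho-quinone methide 11 (not isolated)
Conditions: 5 (1.3 equiv), n-BuLi (2.6 equiv), THF, −78 to 0 °C; MgBr2·OEt2 (1.5 equiv), −78 °C; then 8 (1.0 equiv, pre-treated with t-BuMgCl 1.0 equiv, THF, −78 °C); −78 °C to rt; aq NH4Cl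
Reagents that add atoms: none
Why: A Shapiro reaction gives the α-arylvinyllithium, which is transmetalated to magnesium; the magnesium alkoxide of 8 then transfers its ortho carbonate to the benzylic oxygen and expels tert-butyl carbonate, and the resulting ortho-quinone methide is captured by 1,4-addition of the vinyl Grignard reagent, which re-aromatises ring A and leaves O1 free and the para carbonate intact.

Step 8
Reactants: 12 tert-butyl 4-{2-[4-(benzyloxy)-2-methoxy-3-(methoxymethoxy)phenyl]prop-2-en-1-yl}-3-hydroxyphenyl carbonate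
Product: 13 tert-butyl 4-{2-[4-(benzyloxy)-2-methoxy-3-(methoxymethoxy)phenyl]prop-2-en-1-yl}-3-(vinyloxy)phenyl carbonate
Conditions: Cu(OAc)2 (1.0 equiv), 2,4,6-trivinylcyclotriboroxane–pyridine complex (0.7 equiv), pyridine (10 equiv), CH2Cl2, rt, dry air
Reagents that add atoms: 2,4,6-trivinylcyclotriboroxane–pyridine complex C=CB1OB(C=C)OB(C=C)O1.c1ccncc1
Why: Copper-mediated oxidative O-vinylation of the phenol with a vinylboron reagent (Chan–Lam type coupling) runs at room temperature under weakly basic conditions that the carbonate, the MOM acetal and the allylic alkene should survive.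

Step 9
Reactants: 13 tert-butyl 4-{2-[4-(benzyloxy)-2-methoxy-3-(methoxymethoxy)phenyl]prop-2-en-1-yl}-3-(vinyloxy)phenyl carbonate
Product: 14 tert-butyl 3-[4-(benzyloxy)-2-methoxy-3-(methoxymethoxy)phenyl]-4H-chromen-7-yl carbonate
Conditions: second-generation Grubbs catalyst (10 mol %), 1,4-benzoquinone (20 mol %), toluene (0.005 M), 80 °C, argon sparge
Reagents that add atoms: none
Why: Olefin metathesis: the ruthenium benzylidene exchanges with the unhindered vinyl ether to give the aryloxy-substituted carbene Ru=CH–OAr at C2, which adds intramolecularly across the 1,1-disubstituted C3=CH2 alkene to a ruthenacyclobutane whose cycloreversion expels Ru=CH2 (ethylene overall) and leaves the C2=C3 double bond. The closest known reaction type is ring-closing metathesis of 1-allyl-2-(vinyloxy)benzenes to 4H-chromenes, here applied to a 2-arylallyl partner that gives a trisubstituted enol ether. The six-membered pyran ring (ring C: O1, C2, C3, C4, C4a, C8a) is closed between the two alkene termini, an unstrained closure because O1 and C4 are already held ortho on ring A. No stereocentre is formed: C3 becomes a prochiral sp2 carbon whose configuration is set in step 10 by the chiral iridium catalyst. The step needs cyclisation to win over migration of the 2-arylallyl double bond into conjugation and over intermolecular metathesis; 1,4-benzoquinone scavenges ruthenium hydrides, high dilution and ethylene removal favour the ring, and the benzyl, MOM and carbonate groups carry no competing alkene.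

Step 10
Reactants: 14 tert-butyl 3-[4-(benzyloxy)-2-methoxy-3-(methoxymethoxy)phenyl]-4H-chromen-7-yl carbonate
Product: 16 tert-butyl (3S)-3-[4-hydroxy-2-methoxy-3-(methoxymethoxy)phenyl]chroman-7-yl carbonate, via benzyl ether 15 (not isolated)
Conditions: [Ir(cod)((S)-t-Bu-PHOX)]BArF (2 mol %; ligand enantiomer fixed by a preliminary screen), H2 (50 bar), CH2Cl2, rt; then solvent switch to EtOAc–EtOH, Pd/C (10 wt %), H2 (1 bar), rt
Reagents that add atoms: none
Why: Iridium-catalysed asymmetric hydrogenation of a trisubstituted cyclic enol ether, where the chiral N,P ligand should direct H to the Re face of C3 (priorities C2 > C1' > C4) to give the (S) centre; palladium is added only after the alkene is consumed, so hydrogenolysis of the benzyl ether frees 4'-OH without a racemic background reduction.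

Step 11
Reactants: 16 tert-butyl (3S)-3-[4-hydroxy-2-methoxy-3-(methoxymethoxy)phenyl]chroman-7-yl carbonate
Product: 17 tert-butyl (3S)-3-[2-methoxy-3-(methoxymethoxy)-4-(3-methylbut-2-en-1-yloxy)phenyl]chroman-7-yl carbonate
Conditions: 3-methylbut-2-en-1-ol (1.5 equiv), PPh3 (1.5 equiv), DIAD (1.5 equiv), THF, 0 °C to rt
Reagents that add atoms: 3-methylbut-2-en-1-ol CC(C)=CCO
Why: Mitsunobu etherification of the only free phenol under neutral conditions avoids a phenoxide that could attack the aryl carbonate, and C3 is not touched.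

Step 12
Reactants: 17 tert-butyl (3S)-3-[2-methoxy-3-(methoxymethoxy)-4-(3-methylbut-2-en-1-yloxy)phenyl]chroman-7-yl carbonate
Product: 19 tert-butyl (3S)-3-[4-hydroxy-2-methoxy-3-(methoxymethoxy)-5-(2-methylbut-3-en-2-yl)phenyl]chroman-7-yl carbonate, via dienone 18 (not isolated)
Conditions: Eu(fod)3 (10 mol %), CHCl3, 60 °C, sealed tube, argon
Reagents that add atoms: none
Why: Lewis acid-catalysed aromatic Claisen rearrangement: the [3,3] shift can only deliver the inverted allyl unit to C5', the one unsubstituted ortho position (C3' bears OMOM, and the para position C1' is blocked so no Cope migration follows), and tautomerisation of dienone 18 restores the phenol; 60 °C is below the onset of carbonate thermolysis.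

Step 13
Reactants: 19 tert-butyl (3S)-3-[4-hydroxy-2-methoxy-3-(methoxymethoxy)-5-(2-methylbut-3-en-2-yl)phenyl]chroman-7-yl carbonate
Product: 20 (3S)-3-[3,4-dihydroxy-2-methoxy-5-(2-methylbut-3-en-2-yl)phenyl]chroman-7-ol
Conditions: HCl (2 M in MeOH, from AcCl/MeOH), degassed, 0 °C to rt
Reagents that add atoms: none
Why: Acidic methanolysis should cleave the MOM acetal and the tert-butyl carbonate in one operation, while dilute acid at ambient temperature should not protonate the monosubstituted alkene and C3 is not epimerisable.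

**Compound list**

1 | 1-(2,3,4-trihydroxyphenyl)ethanone | CC(=O)c1ccc(O)c(O)c1O | starting material
2 | 1-[4-(benzyloxy)-2,3-dihydroxyphenyl]ethanone | CC(=O)c1ccc(OCc2ccccc2)c(O)c1O | intermediate
3 | 1-[4-(benzyloxy)-2-hydroxy-3-(methoxymethoxy)phenyl]ethanone | CC(=O)c1ccc(OCc2ccccc2)c(OCOC)c1O | intermediate
4 | 1-[4-(benzyloxy)-2-methoxy-3-(methoxymethoxy)phenyl]ethanone | CC(=O)c1ccc(OCc2ccccc2)c(OCOC)c1OC | intermediate
5 | (E)-N'-{1-[4-(benzyloxy)-2-methoxy-3-(methoxymethoxy)phenyl]ethylidene}-2,4,6-triisopropylbenzenesulfonohydrazide | C/C(=N\NS(=O)(=O)c1c(C(C)C)cc(C(C)C)cc1C(C)C)c1ccc(OCc2ccccc2)c(OCOC)c1OC | intermediate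
6 | 2,4-dihydroxybenzaldehyde | O=Cc1ccc(O)cc1O | starting material
7 | 2,4-bis(tert-butoxycarbonyloxy)benzaldehyde | O=Cc1ccc(OC(=O)OC(C)(C)C)cc1OC(=O)OC(C)(C)C | intermediate
8 | 2,4-bis(tert-butoxycarbonyloxy)benzyl alcohol | OCc1ccc(OC(=O)OC(C)(C)C)cc1OC(=O)OC(C)(C)C | intermediate
9 | {1-[4-(benzyloxy)-2-methoxy-3-(methoxymethoxy)phenyl]vinyl}lithium | [Li]C(=C)c1ccc(OCc2ccccc2)c(OCOC)c1OC | intermediate
10 | {1-[4-(benzyloxy)-2-methoxy-3-(methoxymethoxy)phenyl]vinyl}magnesium bromide | Br[Mg]C(=C)c1ccc(OCc2ccccc2)c(OCOC)c1OC | intermediate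
11 | 3-(tert-butoxycarbonyloxy)-6-methylidenecyclohexa-2,4-dien-1-one | C=C1C=CC(OC(=O)OC(C)(C)C)=CC1=O | intermediate
12 | tert-butyl 4-{2-[4-(benzyloxy)-2-methoxy-3-(methoxymethoxy)phenyl]prop-2-en-1-yl}-3-hydroxyphenyl carbonate | C=C(Cc1ccc(OC(=O)OC(C)(C)C)cc1O)c1ccc(OCc2ccccc2)c(OCOC)c1OC | intermediate
13 | tert-butyl 4-{2-[4-(benzyloxy)-2-methoxy-3-(methoxymethoxy)phenyl]prop-2-en-1-yl}-3-(vinyloxy)phenyl carbonate | C=COc1cc(OC(=O)OC(C)(C)C)ccc1CC(=C)c1ccc(OCc2ccccc2)c(OCOC)c1OC | intermediate
14 | tert-butyl 3-[4-(benzyloxy)-2-methoxy-3-(methoxymethoxy)phenyl]-4H-chromen-7-yl carbonate | CC(C)(C)OC(=O)Oc1ccc2c(c1)OC=C(C2)c1ccc(OCc2ccccc2)c(OCOC)c1OC | intermediate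
15 | tert-butyl (3S)-3-[4-(benzyloxy)-2-methoxy-3-(methoxymethoxy)phenyl]chroman-7-yl carbonate | COc1c([C@H]2COc3cc(OC(=O)OC(C)(C)C)ccc3C2)ccc(OCc2ccccc2)c1OCOC | intermediate
16 | tert-butyl (3S)-3-[4-hydroxy-2-methoxy-3-(methoxymethoxy)phenyl]chroman-7-yl carbonate | COc1c([C@H]2COc3cc(OC(=O)OC(C)(C)C)ccc3C2)ccc(O)c1OCOC | intermediate
17 | tert-butyl (3S)-3-[2-methoxy-3-(methoxymethoxy)-4-(3-methylbut-2-en-1-yloxy)phenyl]chroman-7-yl carbonate | COc1c([C@H]2COc3cc(OC(=O)OC(C)(C)C)ccc3C2)ccc(OCC=C(C)C)c1OCOC | intermediate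
18 | tert-butyl (3S)-3-[3-methoxy-4-(methoxymethoxy)-6-(2-methylbut-3-en-2-yl)-5-oxocyclohexa-1,3-dien-1-yl]chroman-7-yl carbonate (both epimers at the ring sp3 carbon) | COC1=C(OCOC)C(=O)C(C(C)(C)C=C)C=C1[C@H]2COc3cc(OC(=O)OC(C)(C)C)ccc3C2 | intermediate
19 | tert-butyl (3S)-3-[4-hydroxy-2-methoxy-3-(methoxymethoxy)-5-(2-methylbut-3-en-2-yl)phenyl]chroman-7-yl carbonate | COc1c([C@H]2COc3cc(OC(=O)OC(C)(C)C)ccc3C2)cc(C(C)(C)C=C)c(O)c1OCOC | intermediate
20 | (3S)-3-[3,4-dihydroxy-2-methoxy-5-(2-methylbut-3-en-2-yl)phenyl]chroman-7-ol | C=CC(C)(C)c1cc([C@H]2COc3cc(O)ccc3C2)c(OC)c(O)c1O | target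

**Step count and risks**

Total step count: 13. Longest linear sequence: 11 steps (steps 1 to 4, then 7 to 13).

Steps most likely to fail:

1. Step 9. The aryloxy-substituted ruthenium carbene may turn over too slowly on the hindered 1,1-disubstituted alkene, so that double-bond migration into conjugation or intermolecular metathesis takes over. Fallback: the C2=C3 bond is made by carbonyl coupling instead of olefin metathesis. Setting out from 13, ozonolysis (O3, CH2Cl2, −78 °C; then Me2S) should cleave both terminal alkenes, the vinyl ether to the aryl formate and the 1,1-disubstituted alkene to the aryl ketone, to give tert-butyl 4-{2-[4-(benzyloxy)-2-methoxy-3-(methoxymethoxy)phenyl]-2-oxoethyl}-3-(formyloxy)phenyl carbonate F1. Low-valent titanium (TiCl3, Zn dust, DME, reflux, slow addition) should then join the ketone carbon C3 to the formate carbon C2 in an intramolecular keto ester McMurry-type cyclisation, which comes back to the route at 14.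

2. Step 10. Facial discrimination by the iridium catalyst may be poor on an enol ether whose C3 carries an ortho-methoxy aryl group, or the acidic iridium hydride may decompose the enol ether. Fallback: resolution replaces asymmetric catalysis. Setting out from 14, Pd/C and H2 (1 bar, EtOAc) should reduce the enol ether without stereocontrol and remove the benzyl group in the same operation, giving racemic tert-butyl 3-[4-hydroxy-2-methoxy-3-(methoxymethoxy)phenyl]chroman-7-yl carbonate F2. Preparative chromatography on a cellulose tris(3,5-dimethylphenylcarbamate) phase should separate it into 16, where the route is rejoined, and tert-butyl (3R)-3-[4-hydroxy-2-methoxy-3-(methoxymethoxy)phenyl]chroman-7-yl carbonate F3, which is discarded.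

3. Step 12. The Lewis acid may ionise the prenyl ether and cause loss of the prenyl group, or the ortho product may rearrange further or add its new phenol to the alkene. Fallback: the tertiary carbon is attached by cross-coupling instead of a sigmatropic shift. Setting out from 16, NBS (1.0 equiv) with i-Pr2NH (10 mol %) in CH2Cl2 at −20 °C should brominate the only free position ortho to the 4'-OH, giving tert-butyl (3S)-3-[5-bromo-4-hydroxy-2-methoxy-3-(methoxymethoxy)phenyl]chroman-7-yl carbonate F4. A γ-selective Suzuki–Miyaura coupling with 3-methylbut-2-enylboronic acid pinacol ester (Pd(OAc)2, 1,1'-bis(di-tert-butylphosphino)ferrocene, K3PO4, THF–H2O, 40 °C) should then bond the tertiary allyl carbon to C5' and come back to the route at 19.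

**Further compounds**

F1 | step 9 | tert-butyl 4-{2-[4-(benzyloxy)-2-methoxy-3-(methoxymethoxy)phenyl]-2-oxoethyl}-3-(formyloxy)phenyl carbonate | O=COc1cc(OC(=O)OC(C)(C)C)ccc1CC(=O)c1ccc(OCc2ccccc2)c(OCOC)c1OC
F2 | step 10 | racemic tert-butyl 3-[4-hydroxy-2-methoxy-3-(methoxymethoxy)phenyl]chroman-7-yl carbonate | COc1c(C2COc3cc(OC(=O)OC(C)(C)C)ccc3C2)ccc(O)c1OCOC
F3 | step 10 | tert-butyl (3R)-3-[4-hydroxy-2-methoxy-3-(methoxymethoxy)phenyl]chroman-7-yl carbonate | COc1c([C@@H]2COc3cc(OC(=O)OC(C)(C)C)ccc3C2)ccc(O)c1OCOC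
F4 | step 12 | tert-butyl (3S)-3-[5-bromo-4-hydroxy-2-methoxy-3-(methoxymethoxy)phenyl]chroman-7-yl carbonate | COc1c([C@H]2COc3cc(OC(=O)OC(C)(C)C)ccc3C2)cc(Br)c(O)c1OCOC
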